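**Plan**
- The target is read as (3E,4R)-3-(4-hydroxy-3,5-dimethoxybenzylidene)-4-(3,4,5-trimethoxybenzyl)dihydrofuran-2(3H)-one. Ring locants are O1, C2(=O), C3, C4, C5; Ar is the syringyl ring and Ar′ the trimethoxyphenyl ring.
- Cuts: O1–C2 first (lactone to γ-hydroxy acid). C2–C3 and C4–C5 are then cut together, which removes CO2 and a hydroxymethyl unit and leaves the allene ArCH=C=CH–CH2Ar′.
- Enabling feature: the exocyclic arylidene carbon, ring carbon C3 (sp2) and ring carbon C4 (sp3, H-bearing) are three contiguous carbons at the oxidation level of a 1,3-disubstituted allene. Its sp carbon accepts the electrophile CO2, and its benzyl-bearing end accepts a nucleophilic CH2O unit, both on one nickel centre.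
- Forward: syringaldehyde → dibromoalkene → acetylide + Weinreb amide of Ar′CH2CO2H → ynone → (S)-propargylic alcohol → (S)-allene → nickel-mediated carboxylation/alkylation → hydrolysis and closure of the only ring (the lactone) last.
- Stereochemistry: one catalyst-controlled ketone reduction sets it. It is then relayed point → axis (diazene retro-ene) → point, and the axis fixes both C4 (R) and the E alkene in the key step.

Key step: step 7

Assumption: the aryl silyl ether is taken to survive n-BuLi at −78 °C, DBU and the organozinc reagent, and to fall only to hydroxide in the last step.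

**Step 1**
Reactants: 1 syringaldehyde (4-hydroxy-3,5-dimethoxybenzaldehyde)
Product: 2 4-(tert-butyldimethylsilyloxy)-3,5-dimethoxybenzaldehyde
Conditions: TBSCl, imidazole, DMF, rt
Reagents that add atoms: tert-butyldimethylsilyl chloride, CC(C)(C)[Si](C)(C)Cl
Why: Imidazole-promoted silylation of a phenol masks the acidic OH for the organolithium, Mitsunobu and organometallic steps.

**Step 2**
Reactants: 2 4-(tert-butyldimethylsilyloxy)-3,5-dimethoxybenzaldehyde
Product: 3 tert-butyl[4-(2,2-dibromovinyl)-2,6-dimethoxyphenoxy]dimethylsilane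
Conditions: CBr4, PPh3, CH2Cl2, 0 °C
Reagents that add atoms: carbon tetrabromide, BrC(Br)(Br)Br
Why: This is the first stage of the Corey–Fuchs reaction, a Wittig-type olefination of the aldehyde by Ph3P=CBr2 under neutral conditions.

**Step 3**
Reactants: 4 2-(3,4,5-trimethoxyphenyl)acetic acid
Product: 5 N-methoxy-N-methyl-2-(3,4,5-trimethoxyphenyl)acetamide
Conditions: CDI, CH2Cl2, rt; then MeNHOMe·HCl, rt
Reagents that add atoms: N,O-dimethylhydroxylamine hydrochloride, CNOC.Cl
Why: Weinreb amide formation through the acyl imidazolide avoids an arylacetyl chloride and its ketene.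

**Step 4**
Reactants: 3 tert-butyl[4-(2,2-dibromovinyl)-2,6-dimethoxyphenoxy]dimethylsilane; 5 N-methoxy-N-methyl-2-(3,4,5-trimethoxyphenyl)acetamide
Product: 7 4-[4-(tert-butyldimethylsilyloxy)-3,5-dimethoxyphenyl]-1-(3,4,5-trimethoxyphenyl)but-3-yn-2-one, via lithium acetylide 6 (not isolated)
Conditions: 3, n-BuLi (2.1 equiv), THF, −78 °C; then 5, −78 to 0 °C; aq. NH4Cl
Reagents that add atoms: none
Why: The second stage of the Corey–Fuchs reaction (Br/Li exchange, Fritsch–Buttenberg–Wiechell shift, deprotonation) gives 6, which adds only once to the Weinreb amide because the chelated tetrahedral adduct holds until the quench.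

**Step 5**
Reactants: 7 4-[4-(tert-butyldimethylsilyloxy)-3,5-dimethoxyphenyl]-1-(3,4,5-trimethoxyphenyl)but-3-yn-2-one
Product: 8 (S)-4-[4-(tert-butyldimethylsilyloxy)-3,5-dimethoxyphenyl]-1-(3,4,5-trimethoxyphenyl)but-3-yn-2-ol
Conditions: Ru[(S,S)-TsNCHPhCHPhNH](p-cymene) (1 mol %, base-free), i-PrOH, rt
Reagents that add atoms: none
Why: In this Noyori–Ikariya transfer hydrogenation of an α,β-acetylenic ketone the alkynyl group takes the place of the π-substituent in the six-membered hydride/proton transfer, so the (S,S) catalyst should set the (S) carbinol, the only catalyst-controlled stereocentre of the route.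

**Step 6**
Reactants: 8 (S)-4-[4-(tert-butyldimethylsilyloxy)-3,5-dimethoxyphenyl]-1-(3,4,5-trimethoxyphenyl)but-3-yn-2-ol
Product: 11 (S)-1-[4-(tert-butyldimethylsilyloxy)-3,5-dimethoxyphenyl]-4-(3,4,5-trimethoxyphenyl)buta-1,2-diene, via Mitsunobu hydrazide 9 (not isolated), via propargylic diazene 10 (not isolated)
Conditions: PPh3, DEAD, THF, −15 °C; 2-nitrobenzenesulfonohydrazide, −15 °C to rt
Reagents that add atoms: none
Why: In the Myers allene synthesis, Mitsunobu displacement with inversion gives 9, loss of sulfinic acid gives 10, and its retro-ene loss of N2 delivers H to the aryl-bearing alkyne carbon on the side of the C–N bond, so the (S) centre should be converted stereospecifically into the (S) axis.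

**Step 7**
Reactants: 11 (S)-1-[4-(tert-butyldimethylsilyloxy)-3,5-dimethoxyphenyl]-4-(3,4,5-trimethoxyphenyl)buta-1,2-diene; 12 iodomethyl pivalate
Product: 15 (2E,3R)-2-[4-(tert-butyldimethylsilyloxy)-3,5-dimethoxybenzylidene]-3-[(pivaloyloxy)methyl]-4-(3,4,5-trimethoxyphenyl)butanoic acid, via pivaloyloxymethylzinc iodide 13 (not isolated), via oxanickelacycle 14 (not isolated)
Conditions: (a) 12, Zn dust, THF, 10 °C; (b) 11, Ni(cod)2 (1.1 equiv), DBU (2.2 equiv), CO2 (1 atm), THF, 0 °C; Ar purge; (c) solution of 13 (3 equiv), 0 °C to rt; 1 M HCl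
Reagents that add atoms: carbon dioxide, O=C=O
Why: Proposed new method: DBU-ligated zerovalent nickel should bind the benzyl-substituted π bond of 11 on the face of the ArC–H (the aryl group lies in the plane of this π bond and shields the other face) and couple it oxidatively with CO2, so that the CO2 carbon bonds to the sp carbon (future C2–C3) and nickel to the benzyl-bearing terminus, closing the transient five-membered oxanickelacycle 14 (in equilibrium with its oxa-π-allyl form) by oxidative cyclisation. After the CO2 is purged, 13 passes its CH2OPiv group to divalent nickel while the carboxylate goes to zinc, and C(sp3)–C(sp3) reductive elimination on the nickel-bearing face forms the future C4–C5 bond with retention. Closest known reaction types: the Ni(cod)2/DBU carboxylation of allenes through such nickelacycles, and the coupling of the oxa-π-allylnickel complexes made from 1,3-dienes and CO2 with organozinc reagents; new are the (acyloxy)methylzinc partner and the axially chiral 1,3-disubstituted allene. The single new stereocentre (R) and the E geometry are both controlled by the (S) axis, because the carboxyl carbon and the CH2OPiv group are delivered to the same face, the carboxyl group ending cis to the vinylic H. The step needs coupling at the benzyl-bearing and not at the aryl-bearing allyl terminus, which retention of the cinnamate conjugation and the σ-bound resting form 14 should secure, and it needs reductive elimination to outrun syn/anti isomerisation and β-hydride loss, which fast zinc-to-nickel transfer at 0 °C and a CH2OPiv group without β-hydrogens favour. No ring of the target closes in this step.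

**Step 8**
Reactants: 15 (2E,3R)-2-[4-(tert-butyldimethylsilyloxy)-3,5-dimethoxybenzylidene]-3-[(pivaloyloxy)methyl]-4-(3,4,5-trimethoxyphenyl)butanoic acid
Product: 17 (3E,4R)-3-(4-hydroxy-3,5-dimethoxybenzylidene)-4-(3,4,5-trimethoxybenzyl)dihydrofuran-2(3H)-one, via hydroxy acid 16 (not isolated)
Conditions: LiOH·H2O, THF/MeOH/H2O (degassed), 50 °C; then 2 M HCl to pH 1, rt
Reagents that add atoms: none
Why: Hydroxide saponifies the pivalate and cleaves the aryl silyl ether, and acidification closes the γ-hydroxy acid 16 by 5-exo-trig lactonisation; the C4–H is only cross-conjugated to the carboxyl group, so the stereocentre should hold.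

**Compound list**
1 | syringaldehyde | COc1cc(C=O)cc(OC)c1O | starting material
2 | 4-(tert-butyldimethylsilyloxy)-3,5-dimethoxybenzaldehyde | COc1cc(C=O)cc(OC)c1O[Si](C)(C)C(C)(C)C | intermediate
3 | tert-butyl[4-(2,2-dibromovinyl)-2,6-dimethoxyphenoxy]dimethylsilane | COc1cc(C=C(Br)Br)cc(OC)c1O[Si](C)(C)C(C)(C)C | intermediate
4 | 2-(3,4,5-trimethoxyphenyl)acetic acid | COc1cc(CC(=O)O)cc(OC)c1OC | starting material
5 | N-methoxy-N-methyl-2-(3,4,5-trimethoxyphenyl)acetamide | COc1cc(CC(=O)N(C)OC)cc(OC)c1OC | intermediate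
6 | lithium [4-(tert-butyldimethylsilyloxy)-3,5-dimethoxyphenyl]acetylide | COc1cc(C#C[Li])cc(OC)c1O[Si](C)(C)C(C)(C)C | intermediate
7 | 4-[4-(tert-butyldimethylsilyloxy)-3,5-dimethoxyphenyl]-1-(3,4,5-trimethoxyphenyl)but-3-yn-2-one | COc1cc(C#CC(=O)Cc2cc(OC)c(OC)c(OC)c2)cc(OC)c1O[Si](C)(C)C(C)(C)C | intermediate
8 | (S)-4-[4-(tert-butyldimethylsilyloxy)-3,5-dimethoxyphenyl]-1-(3,4,5-trimethoxyphenyl)but-3-yn-2-ol | COc1cc(C#C[C@@H](O)Cc2cc(OC)c(OC)c(OC)c2)cc(OC)c1O[Si](C)(C)C(C)(C)C | intermediate
9 | N-[(R)-propargyl]-2-nitrobenzenesulfonohydrazide formed from 8 with inversion | COc1cc(C#C[C@H](N(N)S(=O)(=O)c3ccccc3[N+](=O)[O-])Cc2cc(OC)c(OC)c(OC)c2)cc(OC)c1O[Si](C)(C)C(C)(C)C | intermediate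
10 | (R)-propargylic diazene | COc1cc(C#C[C@H](N=N)Cc2cc(OC)c(OC)c(OC)c2)cc(OC)c1O[Si](C)(C)C(C)(C)C | intermediate
11 | (S)-1-[4-(tert-butyldimethylsilyloxy)-3,5-dimethoxyphenyl]-4-(3,4,5-trimethoxyphenyl)buta-1,2-diene | COc1cc(C([H])=[C@@]=C([H])Cc2cc(OC)c(OC)c(OC)c2)cc(OC)c1O[Si](C)(C)C(C)(C)C | intermediate
12 | iodomethyl pivalate | CC(C)(C)C(=O)OCI | starting material
13 | (pivaloyloxy)methylzinc iodide | CC(C)(C)C(=O)OC[Zn]I | intermediate
14 | oxanickelacycle (σ-allyl form, DBU ligands on nickel not drawn) | COc1cc(/C=C2/C(=O)O[Ni][C@@H]2Cc2cc(OC)c(OC)c(OC)c2)cc(OC)c1O[Si](C)(C)C(C)(C)C | intermediate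
15 | (2E,3R)-2-[4-(tert-butyldimethylsilyloxy)-3,5-dimethoxybenzylidene]-3-[(pivaloyloxy)methyl]-4-(3,4,5-trimethoxyphenyl)butanoic acid | COc1cc(/C=C(/C(=O)O)[C@H](COC(=O)C(C)(C)C)Cc2cc(OC)c(OC)c(OC)c2)cc(OC)c1O[Si](C)(C)C(C)(C)C | intermediate
16 | (2E,3R)-2-(4-hydroxy-3,5-dimethoxybenzylidene)-3-(hydroxymethyl)-4-(3,4,5-trimethoxyphenyl)butanoic acid | COc1cc(/C=C(/C(=O)O)[C@H](CO)Cc2cc(OC)c(OC)c(OC)c2)cc(OC)c1O | intermediate
17 | (3E,4R)-3-(4-hydroxy-3,5-dimethoxybenzylidene)-4-(3,4,5-trimethoxybenzyl)dihydrofuran-2(3H)-one | COc1cc(/C=C2/C(=O)OC[C@@H]2Cc2cc(OC)c(OC)c(OC)c2)cc(OC)c1O | target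

Total step count: 8. Longest linear sequence: 7 (steps 1, 2, 4, 5, 6, 7, 8).

**Steps most likely to fail**

1. Step 7.
   - What may go wrong: coupling at the aryl-bearing allyl terminus; loss of the axial information by syn/anti isomerisation of the allylnickel; β-hydride loss to the conjugated diene; a second carboxylation if CO2 is not fully removed.
   - Fallback (known chemistry, the two bonds made separately), from 8 back to 17: MsCl/Et3N converts 8 into the (S)-mesylate F1.
   - Pd(OAc)2/PPh3 with Et2Zn and monomeric formaldehyde in THF at −20 °C follows. Zerovalent palladium adds anti in the SN2′ sense, the allenylpalladium is transmetalated to an allenylzinc, and this adds through a cyclic SE2′ transition state. The result should be the (R)-homopropargylic alcohol F2, with net inversion at the former carbinol carbon.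
   - ClCO2Et/pyridine gives the ethyl carbonate F3.
   - Ti(OiPr)4/2 i-PrMgCl in Et2O (−50 to −20 °C) forms the alkyne complex of divalent titanium. Intramolecular nucleophilic acyl substitution and protonolysis of the remaining vinyl–titanium bond (cis to the new acyl group) should give the (E)-silyl-protected lactone F4.
   - TBAF/AcOH in THF at 0 °C then frees the phenol and gives 17.

2. Step 6.
   - What may go wrong: slow Mitsunobu displacement next to the benzyl group; partial ionisation with erosion of the stereochemical relay; isomerisation of the skipped aryl-allene CH2 to the diene.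
   - Fallback, from 8 back to 11: ClCO2Me/pyridine gives the methyl carbonate F5.
   - Pd2(dba)3·CHCl3/n-Bu3P with HCO2NH4 in THF at rt effects hydrogenolysis: anti SN2′ oxidative addition of zerovalent palladium, decarboxylation of formate, and reductive elimination of the allenylpalladium hydride.
   - The hydride arrives anti to the departed oxygen, the same sense as in the diazene route, so 11 should result.

3. Step 5.
   - What may go wrong: isomerisation of the doubly activated CH2 of the ynone to an allenyl ketone before hydride transfer; insufficient facial discrimination between the two large substituents.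
   - Fallback (resolution instead of asymmetric catalysis), from 7 back to 8: NaBH4/CeCl3·7H2O in MeOH at −78 °C gives the racemic propargylic alcohol F6.
   - Esterification with (S)-O-methylmandelic acid (DCC, DMAP) and chromatographic separation of the diastereomers gives the ester of the (S)-carbinol F7.
   - DIBAL-H in CH2Cl2 at −78 °C releases 8 without touching the aryl silyl ether.

**Further compounds**
F1 | step 7 | (S)-4-[4-(tert-butyldimethylsilyloxy)-3,5-dimethoxyphenyl]-1-(3,4,5-trimethoxyphenyl)but-3-yn-2-yl methanesulfonate | COc1cc(C#C[C@@H](OS(C)(=O)=O)Cc2cc(OC)c(OC)c(OC)c2)cc(OC)c1O[Si](C)(C)C(C)(C)C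
F2 | step 7 | (R)-4-[4-(tert-butyldimethylsilyloxy)-3,5-dimethoxyphenyl]-2-(3,4,5-trimethoxybenzyl)but-3-yn-1-ol | COc1cc(C#C[C@H](CO)Cc2cc(OC)c(OC)c(OC)c2)cc(OC)c1O[Si](C)(C)C(C)(C)C
F3 | step 7 | ethyl carbonate of F2 | COc1cc(C#C[C@H](COC(=O)OCC)Cc2cc(OC)c(OC)c(OC)c2)cc(OC)c1O[Si](C)(C)C(C)(C)C
F4 | step 7 | (3E,4R)-3-[4-(tert-butyldimethylsilyloxy)-3,5-dimethoxybenzylidene]-4-(3,4,5-trimethoxybenzyl)dihydrofuran-2(3H)-one | COc1cc(/C=C2/C(=O)OC[C@@H]2Cc2cc(OC)c(OC)c(OC)c2)cc(OC)c1O[Si](C)(C)C(C)(C)C
F5 | step 6 | methyl carbonate of 8 | COc1cc(C#C[C@@H](OC(=O)OC)Cc2cc(OC)c(OC)c(OC)c2)cc(OC)c1O[Si](C)(C)C(C)(C)C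
F6 | step 5 | racemic 4-[4-(tert-butyldimethylsilyloxy)-3,5-dimethoxyphenyl]-1-(3,4,5-trimethoxyphenyl)but-3-yn-2-ol | COc1cc(C#CC(O)Cc2cc(OC)c(OC)c(OC)c2)cc(OC)c1O[Si](C)(C)C(C)(C)C
F7 | step 5 | (S)-2-methoxy-2-phenylacetate of the (S)-carbinol 8 | COc1cc(C#C[C@@H](OC(=O)[C@@H](OC)c3ccccc3)Cc2cc(OC)c(OC)c(OC)c2)cc(OC)c1O[Si](C)(C)C(C)(C)C
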